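**Plan**
1. Retrosynthesis: the nine O-benzyl groups come off last; the seven-membered ring C is cut at the bond between the aryl-bearing methine and the resorcinol ring (epoxide Friedel–Crafts), then the stilbene C=C (Horner–Wadsworth–Emmons).
2. Benzene ring A of the upper dihydrobenzofuran is cut at C3a–C7a, C7–C6 and C5–C4 into an ynol-ether diyne and benzyloxyacetylene; the diyne is cut at C2–C3 into a propargylic mesylate and the lower-half aldehyde.
3. What allows this: ring A is 1,2,3,5-tetrasubstituted (C3a, C7a–O1, C4–carbon, C6–oxygen; C5 and C7 bear H) and fused to furan ring B, whose O1–C2–C3 segment serves as a three-atom tether between the two alkynes.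
4. Forward: lower dihydrobenzofuran, then middle dihydrobenzofuran (carbene C–H insertion and C2 epimerisation each), anti propargylation, ynol ether, rings A and B together by (2+2+2), stilbene, epoxide, ring C, debenzylation.
5. Stereochemistry: C3 of the lower and middle rings from a chiral dirhodium carboxylate, their C2 by trans equilibration; upper C3 and C2 from an (S)-propargylic alcohol (asymmetric alkynylation) by chirality transfer and anti addition; the two ring C centres from Shi epoxidation and invertive ring closure.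

Key step: step 20

Remark: Rh2(PTAD)4 (steps 6, 11) is defined in each step as the antipode that gives 3R. The absolute sense of induction of (R)-BINOL/Ti(OiPr)4 (step 13) and the D-fructose-derived Shi ketone (step 25) is assigned by analogy with the closest substrate classes; if the opposite sense is found, the mirror-image catalyst is used.

Abbreviations: Bn = benzyl; TBS = tert-butyldimethylsilyl; ArP = 4-(benzyloxy)phenyl; ArR = 3,5-bis(benzyloxy)phenyl; BOB = 4-(benzyloxy)benzyl; Lw = (2R,3R)-6-(benzyloxy)-2-ArP-3-ArR-2,3-dihydro-1-benzofuran-4-yl (trans); LwM = (2R,3R)-2-ArP-3-Lw-2,3-dihydro-1-benzofuran-5-yl (trans); Rh2(PTAD)4 = dirhodium tetrakis[(1-adamantyl)(N-phthalimido)acetate].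

**Route**

Step 1
Reactants: 1 2-bromo-4,6-dimethoxybenzaldehyde
Product: 2 2-bromo-4,6-dihydroxybenzaldehyde
Conditions: BBr3, CH2Cl2, −78 °C → rt; H2O
Reagents that add atoms: none
Why: Boron tribromide demethylation cleaves both aryl methyl ethers and leaves the aldehyde and the aryl bromide alone.

Step 2
Reactants: 2 2-bromo-4,6-dihydroxybenzaldehyde
Product: 3 4-(benzyloxy)-2-bromo-6-hydroxybenzaldehyde
Conditions: BnBr (1.05 equiv), NaHCO3, KI (cat.), MeCN, 70 °C
Reagents that add atoms: benzyl bromide, BrCc1ccccc1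
Why: Williamson etherification should occur at the 4-OH because the 6-OH is held in a hydrogen bond to the formyl group and is less nucleophilic under weak base.

Step 3
Reactants: 3 4-(benzyloxy)-2-bromo-6-hydroxybenzaldehyde; 4 4-(benzyloxy)benzyl chloride
Product: 5 4-(benzyloxy)-2-(BOB-oxy)-6-bromobenzaldehyde
Conditions: K2CO3, KI (cat.), DMF, 60 °C
Reagents that add atoms: none
Why: Williamson etherification of the remaining chelated phenol under stronger base installs the OCH2 group into which the carbene will later insert.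

Step 4
Reactants: 5 4-(benzyloxy)-2-(BOB-oxy)-6-bromobenzaldehyde
Product: 6 4-(benzyloxy)-2-(BOB-oxy)-6-bromobenzonitrile
Conditions: I2, 28% aq. NH3, THF, rt
Reagents that add atoms: ammonia, N
Why: Oxidative aldehyde-to-nitrile conversion through the aldimine and its N-iodo derivative is mild enough for the acid-labile BOB ether and prepares a ketimine route to a hydrazone that a di-ortho-substituted ketone would not form readily.

Step 5
Reactants: 6 4-(benzyloxy)-2-(BOB-oxy)-6-bromobenzonitrile; 7 1,3-bis(benzyloxy)-5-bromobenzene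
Product: 10 hydrazone of [4-(benzyloxy)-2-(BOB-oxy)-6-bromophenyl](ArR)methanone, via arylmagnesium bromide 8 (not isolated), via N–H ketimine 9 (not isolated)
Conditions: 7, Mg, THF, 50 °C; 6, CuBr (5 mol%), THF, 60 °C; MeOH; N2H4·H2O, AcOH (cat.), EtOH, 75 °C
Reagents that add atoms: hydrazine (as hydrate), NN
Why: Copper-promoted Grignard addition to the hindered nitrile gives the N–H ketimine, and transimination with hydrazine then gives the hydrazone while the aryl bromide is inert to the magnesium reagent.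

Step 6
Reactants: 10 hydrazone of [4-(benzyloxy)-2-(BOB-oxy)-6-bromophenyl](ArR)methanone
Product: 12 (2S,3R)-6-(benzyloxy)-2-ArP-3-ArR-4-bromo-2,3-dihydro-1-benzofuran (cis), via diaryldiazomethane 11 (not isolated)
Conditions: MnO2, CH2Cl2, 0 °C, filtration; Rh2(PTAD)4 (1 mol%, antipode giving the (2S,3R)-product), CH2Cl2, −20 °C → rt
Reagents that add atoms: none
Why: Hydrazone oxidation gives the diaryldiazomethane, whose donor/donor rhodium carbene undergoes enantioselective intramolecular 1,5 C–H insertion into the benzylic OCH2 group, a reaction type established for 2,3-diaryl-dihydrobenzofurans of resveratrol dimers, with the chiral carboxylate setting C3 (R) and the insertion delivering the cis ring.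

Step 7
Reactants: 12 (2S,3R)-6-(benzyloxy)-2-ArP-3-ArR-4-bromo-2,3-dihydro-1-benzofuran (cis)
Product: 13 (2R,3R)-6-(benzyloxy)-2-ArP-3-ArR-4-bromo-2,3-dihydro-1-benzofuran (trans; Lw–Br)
Conditions: CF3CO2H, CH2Cl2, 0 °C → rt
Reagents that add atoms: none
Why: Acid-mediated epimerisation by reversible ionisation of the C2–O bond to the 4-benzyloxybenzyl cation and re-closure gives the thermodynamically preferred trans ring, inverting C2 to R while C3 is untouched.

Step 8
Reactants: 14 5-formyl-2-hydroxybenzonitrile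
Product: 15 5-(1,3-dioxolan-2-yl)-2-hydroxybenzonitrile
Conditions: HOCH2CH2OH, PPTS (cat.), toluene, reflux, Dean–Stark
Reagents that add atoms: ethane-1,2-diol, OCCO
Why: Acetalisation masks the aldehyde against the organolithium and hydrazine used later, and is done before the acid-labile BOB ether is present.

Step 9
Reactants: 15 5-(1,3-dioxolan-2-yl)-2-hydroxybenzonitrile; 4 4-(benzyloxy)benzyl chloride
Product: 16 2-(BOB-oxy)-5-(1,3-dioxolan-2-yl)benzonitrile
Conditions: K2CO3, DMF, 50 °C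
Reagents that add atoms: none
Why: Williamson etherification of an acidic cyanophenol proceeds under mild base without touching the acetal.

Step 10
Reactants: 13 Lw–Br; 16 2-(BOB-oxy)-5-(1,3-dioxolan-2-yl)benzonitrile
Product: 19 hydrazone of [2-(BOB-oxy)-5-(1,3-dioxolan-2-yl)phenyl](Lw)methanone, via aryllithium 17 (not isolated), via N–H ketimine 18 (not isolated)
Conditions: n-BuLi, THF, −78 °C; 16, −78 → 0 °C; MeOH; N2H4·H2O, AcOH (cat.), EtOH, 70 °C
Reagents that add atoms: hydrazine (as hydrate), NN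
Why: Bromine–lithium exchange, 1,2-addition to the nitrile and transimination give the hindered hydrazone under a hydrazine-buffered medium in which the dioxolane and both stereocentres of Lw are stable.

Step 11
Reactants: 19 hydrazone of [2-(BOB-oxy)-5-(1,3-dioxolan-2-yl)phenyl](Lw)methanone
Product: 21 (2S,3R)-2-ArP-3-Lw-5-(1,3-dioxolan-2-yl)-2,3-dihydro-1-benzofuran (cis middle ring), via diaryldiazomethane 20 (not isolated)
Conditions: MnO2, CH2Cl2, 0 °C, filtration; Rh2(PTAD)4 (1 mol%, antipode giving the (2S,3R)-product), CH2Cl2, −20 °C → rt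
Reagents that add atoms: none
Why: The same donor/donor carbene 1,5 C–H insertion closes the middle ring under catalyst control (C3 R, C2 S, cis), and the five-membered insertion into the activated ether CH2 is expected to outrun attack of the carbene on the neighbouring ArR ring.

Step 12
Reactants: 21 (2S,3R)-2-ArP-3-Lw-5-(1,3-dioxolan-2-yl)-2,3-dihydro-1-benzofuran (cis middle ring)
Product: 22 LwM–CHO, (2R,3R)-2-ArP-3-Lw-2,3-dihydro-1-benzofuran-5-carbaldehyde
Conditions: CF3CO2H, CH2Cl2/H2O (20:1), −20 → 0 °C; Et3N quench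
Reagents that add atoms: water, O
Why: Aqueous acid hydrolyses the dioxolane and epimerises C2 of the middle ring to R through the reversible 4-benzyloxybenzyl cation (thermodynamic trans), with low temperature and early quenching meant to keep that cation from being captured by the nearby ArR ring.

Step 13
Reactants: 23 3,5-bis(benzyloxy)benzaldehyde; 24 tert-butyldimethyl(prop-2-yn-1-yloxy)silane
Product: 25 (S)-1-ArR-4-(TBS-oxy)but-2-yn-1-ol
Conditions: Et2Zn, 24, toluene, rt; (R)-BINOL (20 mol%), Ti(OiPr)4 (50 mol%), CH2Cl2; 23, rt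
Reagents that add atoms: none
Why: Catalytic asymmetric addition of an alkynylzinc to an aryl aldehyde under titanium–BINOLate control should deliver the (S)-carbinol, the ligand fixing the aldehyde face.

Step 14
Reactants: 25 (S)-1-ArR-4-(TBS-oxy)but-2-yn-1-ol
Product: 26 (S)-1-ArR-4-(TBS-oxy)but-2-yn-1-yl methanesulfonate
Conditions: MsCl, Et3N, CH2Cl2, −78 °C; used without chromatography
Reagents that add atoms: methanesulfonyl chloride, CS(=O)(=O)Cl
Why: O-Sulfonylation proceeds with retention, and the meta-alkoxy groups do not stabilise the benzylic cation, so the mesylate should survive at low temperature.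

Step 15
Reactants: 26 (S)-1-ArR-4-(TBS-oxy)but-2-yn-1-yl methanesulfonate; 22 LwM–CHO
Product: 28 (1R,2R)-2-ArR-1-LwM-5-(TBS-oxy)pent-3-yn-1-ol (anti), via allenylindium 27 (not isolated)
Conditions: Pd(dppf)Cl2 (5 mol%), InI (1.5 equiv), THF/HMPA (3:1), rt
Reagents that add atoms: none
Why: Zerovalent palladium displaces the mesylate in anti SN2′ fashion and transmetalation to indium with retention gives the (M)-allenylindium, which adds to the aldehyde through a cyclic SE2′ transition state (propargylic umpolung/allenylmetal addition), so that C2 is set R by transfer of axial chirality and C1 is set R by the anti preference of the closed transition state.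

Step 16
Reactants: 28 (1R,2R)-2-ArR-1-LwM-5-(TBS-oxy)pent-3-yn-1-ol
Product: 29 (1R,2R)-2-ArR-1-[(E)-1,2-dichlorovinyloxy]-1-LwM-5-(TBS-oxy)pent-3-yne
Conditions: KH, THF, 0 °C; Cl2C=CHCl, −50 °C → rt
Reagents that add atoms: trichloroethylene, ClC=C(Cl)Cl
Why: The potassium alkoxide adds to dichloroacetylene generated in situ from trichloroethylene (addition–elimination) to give the (E)-dichlorovinyl ether without touching either stereocentre.

Step 17
Reactants: 29 (1R,2R)-2-ArR-1-[(E)-1,2-dichlorovinyloxy]-1-LwM-5-(TBS-oxy)pent-3-yne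
Product: 30 (1R,2R)-2-ArR-1-(ethynyloxy)-1-LwM-5-(TBS-oxy)pent-3-yne
Conditions: n-BuLi (2.2 equiv), Et2O, −78 °C; MeOH, −78 °C; cold filtration through basic alumina, used at once
Reagents that add atoms: none
Why: Dehydrochlorination to the chloroalkynyl ether and chlorine–lithium exchange give the lithium alkynyl ether, whose protonation furnishes the terminal ynol ether, which is kept cold because benzylic alkynyl ethers rearrange on warming.

Step 18
Reactants: 31 benzyl alcohol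
Product: 32 benzyl (E)-1,2-dichlorovinyl ether
Conditions: KH, THF, 0 °C; Cl2C=CHCl, −50 °C → rt
Reagents that add atoms: trichloroethylene, ClC=C(Cl)Cl
Why: The same alkoxide addition to in situ dichloroacetylene is standard for simple primary alcohols.

Step 19
Reactants: 32 benzyl (E)-1,2-dichlorovinyl ether
Product: 33 benzyloxyacetylene (benzyl ethynyl ether)
Conditions: n-BuLi (2.1 equiv), Et2O, −78 °C; MeOH; kept as a cold Et2O/pentane solution
Reagents that add atoms: none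
Why: Elimination and chlorine–lithium exchange followed by protonation give the alkoxyacetylene, chosen so that the oxygen it brings to C6 carries a benzyl group like all other phenols.

Step 20
Reactants: 30 (1R,2R)-2-ArR-1-(ethynyloxy)-1-LwM-5-(TBS-oxy)pent-3-yne; 33 benzyloxyacetylene
Product: 34 (2R,3R)-6-(benzyloxy)-3-ArR-2-LwM-4-[(TBS-oxy)methyl]-2,3-dihydro-1-benzofuran (trans)
Conditions: RhCl(PPh3)3 (10 mol%), 33 (5 equiv, slow addition), toluene, 25 °C
Reagents that add atoms: none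
Why: Proposed new method: oxidative cyclisation of the ynol ether and the propargylic alkyne of 30 on monovalent rhodium should give a bicyclic rhodacyclopentadiene, the new C3a–C7a bond between the two inner alkyne carbons closing furan ring B over the O1–C2–C3 tether; insertion of 33 into the less hindered Rh–C7 bond and C–C reductive elimination then form C7–C6 and C5–C4 and close benzene ring A. The closest known reaction type is the RhCl(PPh3)3-catalysed (2+2+2) cyclotrimerisation of 1,6-diynes with terminal alkynes, in particular of ynamide-tethered diynes that give indolines at room temperature; a diyne tethered through an ynol-ether oxygen has not been shown, but it is the oxygen counterpart of the ynamide. No stereocentre is formed: C2 and C3 lie in the tether, are not bonded to the metal and meet no acid or base, so the trans relationship from step 15 is carried over unchanged. The step needs regioselectivity (benzyloxy at C6, not C5): the oxygen-bearing carbon of 33 must bond to the unsubstituted terminus C7, which the bulk of the CH2OTBS group on the other α-carbon of the metallacycle and the meta preference of this catalyst with diynes substituted at one terminus should secure. It also needs chemoselectivity over homotrimerisation of 33 and over thermal decay of both ynol ethers, which slow addition of excess 33 at 25 °C addresses.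

Step 21
Reactants: 34 (2R,3R)-6-(benzyloxy)-3-ArR-2-LwM-4-[(TBS-oxy)methyl]-2,3-dihydro-1-benzofuran
Product: 35 [(2R,3R)-6-(benzyloxy)-3-ArR-2-LwM-2,3-dihydro-1-benzofuran-4-yl]methanol
Conditions: Bu4NF, THF, 0 °C
Reagents that add atoms: none
Why: Fluoride-mediated desilylation frees the primary benzylic alcohol under non-acidic conditions that spare the benzyl ethers and all three dihydrofuran rings.

Step 22
Reactants: 35 [(2R,3R)-6-(benzyloxy)-3-ArR-2-LwM-2,3-dihydro-1-benzofuran-4-yl]methanol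
Product: 36 (2R,3R)-6-(benzyloxy)-3-ArR-2-LwM-2,3-dihydro-1-benzofuran-4-carbaldehyde
Conditions: MnO2, CH2Cl2, rt
Reagents that add atoms: none
Why: Activated manganese dioxide oxidises the benzylic alcohol selectively to the aldehyde under neutral conditions.

Step 23
Reactants: 4 4-(benzyloxy)benzyl chloride
Product: 37 diethyl [4-(benzyloxy)benzyl]phosphonate
Conditions: P(OEt)3, neat, 140 °C
Reagents that add atoms: triethyl phosphite, CCOP(OCC)OCC
Why: Michaelis–Arbuzov reaction of a reactive benzylic chloride gives the phosphonate directly.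

Step 24
Reactants: 36 (2R,3R)-6-(benzyloxy)-3-ArR-2-LwM-2,3-dihydro-1-benzofuran-4-carbaldehyde; 37 diethyl [4-(benzyloxy)benzyl]phosphonate
Product: 38 (2R,3R)-6-(benzyloxy)-3-ArR-2-LwM-4-[(E)-2-ArP-ethenyl]-2,3-dihydro-1-benzofuran
Conditions: KOtBu, THF, 0 °C → rt
Reagents that add atoms: none
Why: Horner–Wadsworth–Emmons olefination of a non-enolisable aryl aldehyde with a benzylic phosphonate gives the (E)-stilbene under thermodynamic control of the elimination.

Step 25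
Reactants: 38 (2R,3R)-6-(benzyloxy)-3-ArR-2-LwM-4-[(E)-2-ArP-ethenyl]-2,3-dihydro-1-benzofuran
Product: 39 (2R,3R)-6-(benzyloxy)-3-ArR-2-LwM-4-[(2R,3R)-3-ArP-oxiran-2-yl]-2,3-dihydro-1-benzofuran
Conditions: D-fructose-derived Shi ketone (30 mol%), Oxone (2KHSO5·KHSO4·K2SO4), K2CO3, Bu4NHSO4, MeCN/(MeO)2CH2/aq. Na2B4O7, 0 °C; chromatography on Et3N-deactivated silica
Reagents that add atoms: potassium peroxymonosulfate (from Oxone), [K+].[O-]S(=O)(=O)OO
Why: Shi epoxidation of a trans-disubstituted stilbene by the chiral dioxirane through the spiro transition state should give the (R,R)-epoxide under reagent control, and the basic buffer protects the acid-labile 4-alkoxyaryl epoxide.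

Step 26
Reactants: 39 (2R,3R)-6-(benzyloxy)-3-ArR-2-LwM-4-[(2R,3R)-3-ArP-oxiran-2-yl]-2,3-dihydro-1-benzofuran
Product: 40 nona-O-benzyl ether of the target (ring C closed; carbinol carbon S, ArP-bearing methine R, upper C2 R and C3 R)
Conditions: BF3·OEt2 (0.5 equiv), CH2Cl2, −78 °C; Et3N quench
Reagents that add atoms: none
Why: Intramolecular Friedel–Crafts epoxide–arene cyclisation: the Lewis acid opens the epoxide at the 4-benzyloxybenzylic carbon and an ortho carbon of the ArR ring on C3 attacks anti to the departing oxygen, closing the seven-membered ring C with inversion at that carbon (R) while the carbinol carbon keeps the epoxide configuration (S by the priority change), the epoxide being far more reactive than the dihydrofuran ethers at this temperature.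

Step 27
Reactants: 40 nona-O-benzyl ether of the target
Product: 41 CNP0132116.1
Conditions: H2 (1 atm), Pd/C (10 wt%), EtOAc/MeOH, rt
Reagents that add atoms: none
Why: Hydrogenolysis removes the nine unhindered aryl benzyl ethers, which cleave much faster than the cyclic secondary benzylic C–O bonds of the three dihydrofuran rings or the secondary benzylic alcohol, and no stereocentre is touched.

**Compound list**
1 | 2-bromo-4,6-dimethoxybenzaldehyde | COc1cc(OC)c(C=O)c(Br)c1 | starting material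
2 | 2-bromo-4,6-dihydroxybenzaldehyde | Oc1cc(O)c(C=O)c(Br)c1 | intermediate
3 | 4-(benzyloxy)-2-bromo-6-hydroxybenzaldehyde | O=Cc1c(O)cc(OCc2ccccc2)cc1Br | intermediate
4 | 4-(benzyloxy)benzyl chloride | ClCc1ccc(OCc2ccccc2)cc1 | starting material
5 | 4-(benzyloxy)-2-(BOB-oxy)-6-bromobenzaldehyde | O=Cc1c(OCc2ccc(OCc3ccccc3)cc2)cc(OCc2ccccc2)cc1Br | intermediate
6 | 4-(benzyloxy)-2-(BOB-oxy)-6-bromobenzonitrile | N#Cc1c(OCc2ccc(OCc3ccccc3)cc2)cc(OCc2ccccc2)cc1Br | intermediate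
7 | 1,3-bis(benzyloxy)-5-bromobenzene | Brc1cc(OCc2ccccc2)cc(OCc2ccccc2)c1 | starting material
8 | [3,5-bis(benzyloxy)phenyl]magnesium bromide | Br[Mg]c1cc(OCc2ccccc2)cc(OCc2ccccc2)c1 | intermediate
9 | N–H ketimine of [4-(benzyloxy)-2-(BOB-oxy)-6-bromophenyl](ArR)methanone | N=C(c1cc(OCc2ccccc2)cc(OCc2ccccc2)c1)c1c(OCc2ccc(OCc3ccccc3)cc2)cc(OCc2ccccc2)cc1Br | intermediate
10 | hydrazone of [4-(benzyloxy)-2-(BOB-oxy)-6-bromophenyl](ArR)methanone | NN=C(c1cc(OCc2ccccc2)cc(OCc2ccccc2)c1)c1c(OCc2ccc(OCc3ccccc3)cc2)cc(OCc2ccccc2)cc1Br | intermediate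
11 | [4-(benzyloxy)-2-(BOB-oxy)-6-bromophenyl](ArR)diazomethane | [N-]=[N+]=C(c1cc(OCc2ccccc2)cc(OCc2ccccc2)c1)c1c(OCc2ccc(OCc3ccccc3)cc2)cc(OCc2ccccc2)cc1Br | intermediate
12 | (2S,3R)-6-(benzyloxy)-2-ArP-3-ArR-4-bromo-2,3-dihydro-1-benzofuran (cis) | Brc1cc(OCc9ccccc9)cc2c1[C@@H](c1cc(OCc9ccccc9)cc(OCc9ccccc9)c1)[C@@H](c1ccc(OCc9ccccc9)cc1)O2 | intermediate
13 | (2R,3R)-6-(benzyloxy)-2-ArP-3-ArR-4-bromo-2,3-dihydro-1-benzofuran (trans; Lw–Br) | Brc1cc(OCc9ccccc9)cc2c1[C@@H](c1cc(OCc9ccccc9)cc(OCc9ccccc9)c1)[C@H](c1ccc(OCc9ccccc9)cc1)O2 | intermediate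
14 | 5-formyl-2-hydroxybenzonitrile | N#Cc1cc(C=O)ccc1O | starting material
15 | 5-(1,3-dioxolan-2-yl)-2-hydroxybenzonitrile | N#Cc1cc(C2OCCO2)ccc1O | intermediate
16 | 2-(BOB-oxy)-5-(1,3-dioxolan-2-yl)benzonitrile | N#Cc1cc(C2OCCO2)ccc1OCc1ccc(OCc2ccccc2)cc1 | intermediate
17 | Lw–Li (aryllithium from 13) | [Li]c1cc(OCc9ccccc9)cc2c1[C@@H](c1cc(OCc9ccccc9)cc(OCc9ccccc9)c1)[C@H](c1ccc(OCc9ccccc9)cc1)O2 | intermediate
18 | N–H ketimine of [2-(BOB-oxy)-5-(1,3-dioxolan-2-yl)phenyl](Lw)methanone | N=C(c1cc(C2OCCO2)ccc1OCc1ccc(OCc9ccccc9)cc1)c1cc(OCc9ccccc9)cc3c1[C@@H](c1cc(OCc9ccccc9)cc(OCc9ccccc9)c1)[C@H](c1ccc(OCc9ccccc9)cc1)O3 | intermediate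
19 | hydrazone of [2-(BOB-oxy)-5-(1,3-dioxolan-2-yl)phenyl](Lw)methanone | NN=C(c1cc(C2OCCO2)ccc1OCc1ccc(OCc9ccccc9)cc1)c1cc(OCc9ccccc9)cc3c1[C@@H](c1cc(OCc9ccccc9)cc(OCc9ccccc9)c1)[C@H](c1ccc(OCc9ccccc9)cc1)O3 | intermediate
20 | [2-(BOB-oxy)-5-(1,3-dioxolan-2-yl)phenyl](Lw)diazomethane | [N-]=[N+]=C(c1cc(C2OCCO2)ccc1OCc1ccc(OCc9ccccc9)cc1)c1cc(OCc9ccccc9)cc3c1[C@@H](c1cc(OCc9ccccc9)cc(OCc9ccccc9)c1)[C@H](c1ccc(OCc9ccccc9)cc1)O3 | intermediate
21 | (2S,3R)-2-ArP-3-Lw-5-(1,3-dioxolan-2-yl)-2,3-dihydro-1-benzofuran (cis middle ring) | C1COC(O1)c1ccc2c(c1)[C@@H](c1cc(OCc9ccccc9)cc3c1[C@@H](c1cc(OCc9ccccc9)cc(OCc9ccccc9)c1)[C@H](c1ccc(OCc9ccccc9)cc1)O3)[C@@H](c1ccc(OCc9ccccc9)cc1)O2 | intermediate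
22 | LwM–CHO, (2R,3R)-2-ArP-3-Lw-2,3-dihydro-1-benzofuran-5-carbaldehyde | O=Cc1ccc2c(c1)[C@@H](c1cc(OCc9ccccc9)cc3c1[C@@H](c1cc(OCc9ccccc9)cc(OCc9ccccc9)c1)[C@H](c1ccc(OCc9ccccc9)cc1)O3)[C@H](c1ccc(OCc9ccccc9)cc1)O2 | intermediate
23 | 3,5-bis(benzyloxy)benzaldehyde | O=Cc1cc(OCc2ccccc2)cc(OCc2ccccc2)c1 | starting material
24 | tert-butyldimethyl(prop-2-yn-1-yloxy)silane | C#CCO[Si](C)(C)C(C)(C)C | starting material
25 | (S)-1-ArR-4-(TBS-oxy)but-2-yn-1-ol | O[C@H](C#CCO[Si](C)(C)C(C)(C)C)c1cc(OCc2ccccc2)cc(OCc2ccccc2)c1 | intermediate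
26 | (S)-1-ArR-4-(TBS-oxy)but-2-yn-1-yl methanesulfonate | CS(=O)(=O)O[C@H](C#CCO[Si](C)(C)C(C)(C)C)c1cc(OCc2ccccc2)cc(OCc2ccccc2)c1 | intermediate
27 | [(M)-1-ArR-4-(TBS-oxy)buta-1,2-dien-3-yl]indium iodide methanesulfonate | [H]C(c1cc(OCc2ccccc2)cc(OCc2ccccc2)c1)=[C@@]=C(CO[Si](C)(C)C(C)(C)C)[In](I)OS(C)(=O)=O | intermediate
28 | (1R,2R)-2-ArR-1-LwM-5-(TBS-oxy)pent-3-yn-1-ol (anti) | c9ccccc9COc1cc(OCc9ccccc9)cc(c1)[C@H](C#CCO[Si](C)(C)C(C)(C)C)[C@@H](O)c1ccc2c(c1)[C@@H](c1cc(OCc9ccccc9)cc3c1[C@@H](c1cc(OCc9ccccc9)cc(OCc9ccccc9)c1)[C@H](c1ccc(OCc9ccccc9)cc1)O3)[C@H](c1ccc(OCc9ccccc9)cc1)O2 | intermediate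
29 | (1R,2R)-2-ArR-1-[(E)-1,2-dichlorovinyloxy]-1-LwM-5-(TBS-oxy)pent-3-yne | c9ccccc9COc1cc(OCc9ccccc9)cc(c1)[C@H](C#CCO[Si](C)(C)C(C)(C)C)[C@@H](O/C(Cl)=C\Cl)c1ccc2c(c1)[C@@H](c1cc(OCc9ccccc9)cc3c1[C@@H](c1cc(OCc9ccccc9)cc(OCc9ccccc9)c1)[C@H](c1ccc(OCc9ccccc9)cc1)O3)[C@H](c1ccc(OCc9ccccc9)cc1)O2 | intermediate
30 | (1R,2R)-2-ArR-1-(ethynyloxy)-1-LwM-5-(TBS-oxy)pent-3-yne | c9ccccc9COc1cc(OCc9ccccc9)cc(c1)[C@H](C#CCO[Si](C)(C)C(C)(C)C)[C@@H](OC#C)c1ccc2c(c1)[C@@H](c1cc(OCc9ccccc9)cc3c1[C@@H](c1cc(OCc9ccccc9)cc(OCc9ccccc9)c1)[C@H](c1ccc(OCc9ccccc9)cc1)O3)[C@H](c1ccc(OCc9ccccc9)cc1)O2 | intermediate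
31 | benzyl alcohol | OCc1ccccc1 | starting material
32 | benzyl (E)-1,2-dichlorovinyl ether | Cl/C=C(/Cl)OCc1ccccc1 | intermediate
33 | benzyloxyacetylene (benzyl ethynyl ether) | C#COCc1ccccc1 | intermediate
34 | (2R,3R)-6-(benzyloxy)-3-ArR-2-LwM-4-[(TBS-oxy)methyl]-2,3-dihydro-1-benzofuran | c9ccccc9COc1cc(OCc9ccccc9)cc(c1)[C@@H]1c2c(cc(OCc9ccccc9)cc2CO[Si](C)(C)C(C)(C)C)O[C@H]1c1ccc2c(c1)[C@@H](c1cc(OCc9ccccc9)cc3c1[C@@H](c1cc(OCc9ccccc9)cc(OCc9ccccc9)c1)[C@H](c1ccc(OCc9ccccc9)cc1)O3)[C@H](c1ccc(OCc9ccccc9)cc1)O2 | intermediate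
35 | [(2R,3R)-6-(benzyloxy)-3-ArR-2-LwM-2,3-dihydro-1-benzofuran-4-yl]methanol | c9ccccc9COc1cc(OCc9ccccc9)cc(c1)[C@@H]1c2c(cc(OCc9ccccc9)cc2CO)O[C@H]1c1ccc2c(c1)[C@@H](c1cc(OCc9ccccc9)cc3c1[C@@H](c1cc(OCc9ccccc9)cc(OCc9ccccc9)c1)[C@H](c1ccc(OCc9ccccc9)cc1)O3)[C@H](c1ccc(OCc9ccccc9)cc1)O2 | intermediate
36 | (2R,3R)-6-(benzyloxy)-3-ArR-2-LwM-2,3-dihydro-1-benzofuran-4-carbaldehyde | c9ccccc9COc1cc(OCc9ccccc9)cc(c1)[C@@H]1c2c(cc(OCc9ccccc9)cc2C=O)O[C@H]1c1ccc2c(c1)[C@@H](c1cc(OCc9ccccc9)cc3c1[C@@H](c1cc(OCc9ccccc9)cc(OCc9ccccc9)c1)[C@H](c1ccc(OCc9ccccc9)cc1)O3)[C@H](c1ccc(OCc9ccccc9)cc1)O2 | intermediate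
37 | diethyl [4-(benzyloxy)benzyl]phosphonate | CCOP(=O)(Cc1ccc(OCc2ccccc2)cc1)OCC | intermediate
38 | (2R,3R)-6-(benzyloxy)-3-ArR-2-LwM-4-[(E)-2-ArP-ethenyl]-2,3-dihydro-1-benzofuran | c9ccccc9COc1cc(OCc9ccccc9)cc(c1)[C@@H]1c2c(cc(OCc9ccccc9)cc2/C=C/c2ccc(OCc9ccccc9)cc2)O[C@H]1c1ccc2c(c1)[C@@H](c1cc(OCc9ccccc9)cc3c1[C@@H](c1cc(OCc9ccccc9)cc(OCc9ccccc9)c1)[C@H](c1ccc(OCc9ccccc9)cc1)O3)[C@H](c1ccc(OCc9ccccc9)cc1)O2 | intermediate
39 | (2R,3R)-6-(benzyloxy)-3-ArR-2-LwM-4-[(2R,3R)-3-ArP-oxiran-2-yl]-2,3-dihydro-1-benzofuran | c9ccccc9COc1cc(OCc9ccccc9)cc(c1)[C@@H]1c2c(cc(OCc9ccccc9)cc2[C@H]3O[C@@H]3c2ccc(OCc9ccccc9)cc2)O[C@H]1c1ccc2c(c1)[C@@H](c1cc(OCc9ccccc9)cc3c1[C@@H](c1cc(OCc9ccccc9)cc(OCc9ccccc9)c1)[C@H](c1ccc(OCc9ccccc9)cc1)O3)[C@H](c1ccc(OCc9ccccc9)cc1)O2 | intermediate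
40 | nona-O-benzyl ether of the target (ring C closed; carbinol carbon S, ArP-bearing methine R; upper, middle and lower dihydrofuran rings each 2R,3R) | c9ccccc9COc1ccc([C@@H]2c3c(OCc9ccccc9)cc(OCc9ccccc9)cc3[C@@H]3c4c(cc(OCc9ccccc9)cc4[C@H]2O)O[C@H]3c2ccc3c(c2)[C@@H](c2cc(OCc9ccccc9)cc4c2[C@@H](c2cc(OCc9ccccc9)cc(OCc9ccccc9)c2)[C@H](c2ccc(OCc9ccccc9)cc2)O4)[C@H](c2ccc(OCc9ccccc9)cc2)O3)cc1 | intermediate
41 | CNP0132116.1 (nine free phenols; carbinol carbon S, all other seven stereocentres R) | Oc1ccc([C@@H]2c3c(O)cc(O)cc3[C@@H]3c4c(cc(O)cc4[C@H]2O)O[C@H]3c2ccc3c(c2)[C@@H](c2cc(O)cc4c2[C@@H](c2cc(O)cc(O)c2)[C@H](c2ccc(O)cc2)O4)[C@H](c2ccc(O)cc2)O3)cc1 | target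

**Count and risks**
Total steps: 27. Longest linear sequence: 20 steps (1–7, 10–12, 15–17, 20–22, 24–27).

Step 20 (key step). What may go wrong: insertion of the alkoxyacetylene in the reverse orientation, homotrimerisation of benzyloxyacetylene outrunning the cross-reaction, or decay of the ynol ether on the metal before oxidative cyclisation. Fallback with known chemistry, setting out from 22 and rejoining at 36: NaBH4 reduction gives the benzylic alcohol F1; Mitsunobu etherification (PPh3, DIAD) with phenol 3 gives the aryl ether aldehyde F2; I2/aq. NH3 gives the nitrile F3; addition of Grignard reagent 8 and exchange with hydrazine as in step 5 give the hydrazone F4; MnO2 oxidation and carbene C–H insertion into the OCH2 group, catalysed by the appropriate Rh2(PTAD)4 enantiomer, give the cis 4-bromo dihydrobenzofuran F5; brief CF3CO2H treatment gives the trans bromide F6; bromine–lithium exchange and DMF then give aldehyde 36.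

Step 12. What may go wrong: after acid-induced opening of the middle dihydrofuran ring, the benzylic cation is captured irreversibly by the neighbouring ArR ring (Friedel–Crafts closure of a seven-membered ring) instead of re-closing on oxygen. Fallback that avoids any benzylic cation, setting out from 13 and rejoining at 22: bromine–lithium exchange of 13 and addition to 5-bromo-2-(TBS-oxy)benzaldehyde F9 (TBSCl, imidazole on 5-bromosalicylaldehyde) give the diarylmethanol F10 (both carbinol epimers), which is acetylated to the acetate F11. CsF in MeCN then releases an o-quinone methide, which is intercepted by the ylide of [4-(benzyloxy)benzyl]dimethylsulfonium tetrafluoroborate F12 (from 4, Me2S and NaBF4) in a base-mediated (4+1) annulation expected to give the trans 5-bromo dihydrobenzofuran F13. The middle-ring configuration is not reagent-controlled here, so the other trans diastereomer would have to be removed by chromatography. Bromine–lithium exchange of F13 and DMF give 22.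

Step 15. What may go wrong: loss of configurational purity of the aryl-substituted allenylmetal through propargyl/allenyl equilibration, or weak anti/syn discrimination with the aryl aldehyde. Fallback, setting out from 25 and rejoining at 28: methyl chloroformate/pyridine gives the propargylic carbonate F7; copper-catalysed anti SN2′ borylation (CuCl, NaOtBu, Xantphos, B2pin2) gives the isolable, configurationally stable (P)-allenylboronate F8, which adds to 22 on warming in toluene through a closed six-membered transition state to give 28.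

Further compounds
F1 | step 20 | LwM–CH2OH, [(2R,3R)-2-ArP-3-Lw-2,3-dihydro-1-benzofuran-5-yl]methanol | OCc1ccc2c(c1)[C@@H](c1cc(OCc9ccccc9)cc3c1[C@@H](c1cc(OCc9ccccc9)cc(OCc9ccccc9)c1)[C@H](c1ccc(OCc9ccccc9)cc1)O3)[C@H](c1ccc(OCc9ccccc9)cc1)O2
F2 | step 20 | 4-(benzyloxy)-2-bromo-6-(LwM-methoxy)benzaldehyde | O=Cc1c(Br)cc(OCc9ccccc9)cc1OCc1ccc2c(c1)[C@@H](c1cc(OCc9ccccc9)cc3c1[C@@H](c1cc(OCc9ccccc9)cc(OCc9ccccc9)c1)[C@H](c1ccc(OCc9ccccc9)cc1)O3)[C@H](c1ccc(OCc9ccccc9)cc1)O2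
F3 | step 20 | 4-(benzyloxy)-2-bromo-6-(LwM-methoxy)benzonitrile | N#Cc1c(Br)cc(OCc9ccccc9)cc1OCc1ccc2c(c1)[C@@H](c1cc(OCc9ccccc9)cc3c1[C@@H](c1cc(OCc9ccccc9)cc(OCc9ccccc9)c1)[C@H](c1ccc(OCc9ccccc9)cc1)O3)[C@H](c1ccc(OCc9ccccc9)cc1)O2
F4 | step 20 | hydrazone of [4-(benzyloxy)-2-bromo-6-(LwM-methoxy)phenyl](ArR)methanone | NN=C(c1cc(OCc9ccccc9)cc(OCc9ccccc9)c1)c1c(Br)cc(OCc9ccccc9)cc1OCc1ccc2c(c1)[C@@H](c1cc(OCc9ccccc9)cc3c1[C@@H](c1cc(OCc9ccccc9)cc(OCc9ccccc9)c1)[C@H](c1ccc(OCc9ccccc9)cc1)O3)[C@H](c1ccc(OCc9ccccc9)cc1)O2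
F5 | step 20 | (2S,3R)-6-(benzyloxy)-3-ArR-4-bromo-2-LwM-2,3-dihydro-1-benzofuran (cis) | c9ccccc9COc1cc(OCc9ccccc9)cc(c1)[C@@H]1c2c(cc(OCc9ccccc9)cc2Br)O[C@@H]1c1ccc2c(c1)[C@@H](c1cc(OCc9ccccc9)cc3c1[C@@H](c1cc(OCc9ccccc9)cc(OCc9ccccc9)c1)[C@H](c1ccc(OCc9ccccc9)cc1)O3)[C@H](c1ccc(OCc9ccccc9)cc1)O2
F6 | step 20 | (2R,3R)-6-(benzyloxy)-3-ArR-4-bromo-2-LwM-2,3-dihydro-1-benzofuran (trans) | c9ccccc9COc1cc(OCc9ccccc9)cc(c1)[C@@H]1c2c(cc(OCc9ccccc9)cc2Br)O[C@H]1c1ccc2c(c1)[C@@H](c1cc(OCc9ccccc9)cc3c1[C@@H](c1cc(OCc9ccccc9)cc(OCc9ccccc9)c1)[C@H](c1ccc(OCc9ccccc9)cc1)O3)[C@H](c1ccc(OCc9ccccc9)cc1)O2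
F7 | step 15 | (S)-1-ArR-4-(TBS-oxy)but-2-yn-1-yl methyl carbonate | COC(=O)O[C@H](C#CCO[Si](C)(C)C(C)(C)C)c1cc(OCc2ccccc2)cc(OCc2ccccc2)c1
F8 | step 15 | (P)-2-[1-ArR-4-(TBS-oxy)buta-1,2-dien-3-yl]-4,4,5,5-tetramethyl-1,3,2-dioxaborolane | [H]C(c1cc(OCc2ccccc2)cc(OCc2ccccc2)c1)=[C@@]=C(CO[Si](C)(C)C(C)(C)C)B1OC(C)(C)C(C)(C)O1
F9 | step 12 | 5-bromo-2-(TBS-oxy)benzaldehyde | O=Cc1cc(Br)ccc1O[Si](C)(C)C(C)(C)C
F10 | step 12 | [5-bromo-2-(TBS-oxy)phenyl](Lw)methanol (both carbinol epimers) | OC(c1cc(Br)ccc1O[Si](C)(C)C(C)(C)C)c1cc(OCc9ccccc9)cc2c1[C@@H](c1cc(OCc9ccccc9)cc(OCc9ccccc9)c1)[C@H](c1ccc(OCc9ccccc9)cc1)O2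
F11 | step 12 | [5-bromo-2-(TBS-oxy)phenyl](Lw)methyl acetate (both epimers) | CC(=O)OC(c1cc(Br)ccc1O[Si](C)(C)C(C)(C)C)c1cc(OCc9ccccc9)cc2c1[C@@H](c1cc(OCc9ccccc9)cc(OCc9ccccc9)c1)[C@H](c1ccc(OCc9ccccc9)cc1)O2
F12 | step 12 | [4-(benzyloxy)benzyl]dimethylsulfonium tetrafluoroborate | C[S+](C)Cc1ccc(OCc2ccccc2)cc1.F[B-](F)(F)F
F13 | step 12 | LwM–Br, (2R,3R)-2-ArP-5-bromo-3-Lw-2,3-dihydro-1-benzofuran (trans) | Brc1ccc2c(c1)[C@@H](c1cc(OCc9ccccc9)cc3c1[C@@H](c1cc(OCc9ccccc9)cc(OCc9ccccc9)c1)[C@H](c1ccc(OCc9ccccc9)cc1)O3)[C@H](c1ccc(OCc9ccccc9)cc1)O2
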